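## Analysis of the target

The target is two bicyclic halves joined by a CH2–CH2 link. The left half is a trans-fused oxepane–cyclohexane (ring A, the seven-membered ether; ring B). The right half is a cis-fused octalin (ring C, the cyclohexene with C(Me)=CH; ring D, the gem-dimethylcyclohexane with a tertiary carbinol).

There are nine stereocentres. Five are in the left half: the CH(OH) of ring A, the O-bearing ring-fusion CH, the quaternary ring-fusion C–Me, the CH that carries the link, and the tertiary carbinol C(Me)OH. On ring B the ring-fusion methyl, the link and the carbinol methyl lie on one face, so the two methyl groups are 1,3-diaxial and the carbinol hydroxyl is equatorial. Four are in the right half: the two ring-fusion CH, the CH that carries the link (all three hydrogens on one face of ring C), and the carbinol of ring D, whose hydroxyl lies on the face of the ring-fusion hydrogens.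

The sensitive groups are two tertiary alcohols, which ionise under acid, and the trisubstituted alkene, which rules out unselective hydrogenation. The cis ring fusion of the octalin next to a carbonyl group is not clearly the stable one and has to be made and kept under kinetic control.

The hard parts are the seven-membered ether, flanked by CMe2 on one side and a quaternary ring-fusion carbon on the other, and the link between two branched ring carbons.

The strategy rests on one structural feature. The O–CMe2–CH(OH) edge of ring A is a 2,2-dimethylfuran-3(2H)-one at the ketone oxidation level. The quaternary ring-fusion carbon lies four atoms from furanone C5 along ring B, so it can be the internal carbon of an isopropenyl group. A (2+2) cycloaddition followed by cleavage of one cyclobutane bond then makes ring B and ring A together.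

## Retrosynthetic reasoning

**Link.** The target 36 is the bis-silyl ether 35 without its protecting groups, and 35 is the alkene 34 after saturation. The bond cut is the one between the two methylene carbons of the link. It lies away from every stereocentre and divides the molecule into two C15 halves. It is made as a C=C bond by Julia–Kocienski olefination of aldehyde 19 with sulfone 33, because addition to an aldehyde tolerates the branching on both sides better than displacement at a β-branched iodide. The forward sequence must then reduce a 1,2-disubstituted alkene beside the trisubstituted ring alkene.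

**Left half, functional groups.** Aldehyde 19 comes from triol 17 through the tris-silyl ether 18. Triol 17 comes from alcohol 16, and 16 from ketone 15. The carbinol of ring A is the only stereocentre not set by ring construction, so it is left to reagent control at the ketone.

**Ring A.** Oxepanone 15 is the photoadduct 14 with one cyclobutane bond cleaved, the bond between the α-carbon of the ketone and the O-bearing carbon. Going backwards, forming that bond contracts the seven-membered ring to a tetrahydrofuranone with a cyclobutane attached. The forward reaction must break this bond and no other, and must put a hydrogen on the ring-fusion carbon trans to the angular methyl.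

**Key disconnection.** Photoadduct 14 is cut at two bonds: the ring-fusion C–C bond (furanone β-carbon to the internal alkene carbon, which closes ring B) and the CH2–CH2 bond of ring A (furanone α-carbon to the alkene terminus). This leads to furanone 13. The furanone brings O–CMe2–C=O complete; the alkene brings the quaternary carbon and its methyl. The forward reaction has to choose one face of the isopropenyl group.

**Furanone.** Furanone 13 comes from ynone 11 by hydration and cyclodehydration, 11 from diol 10, and 10 from aldehyde 8 and the alkynol 9. The bond cut joins the aldehyde carbon to the alkyne.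

**Tether.** Aldehyde 8 comes from epoxide 7 and the dioxane 6, in which the prenyl terminus of geraniol is a latent aldehyde. It is kept as an alkene until the tertiary hydroxyl is tied into the dioxane, because a free hydroxyl four atoms from an aldehyde would close onto it. Dioxane 6 comes from diol 4 and the ketal 5. Diol 4 comes from epoxide 2 and the Grignard reagent 3 by opening at C2 with inversion, and 2 from geraniol 1. One Sharpless epoxidation supplies both stereocentres of the tether.

**Right half, functional groups.** Sulfone 33 comes from alkene 31 by Markovnikov hydration of an exocyclic methylene. Oxygen must arrive from the convex face, whereas a methyl nucleophile adding to the ketone would arrive from that same face and give the wrong carbinol. Alkene 31 comes from sulfide 30, 30 from ketone 29, and 29 from alcohol 28. Alcohol 28 comes from the dienone 26 by hydroboration of the exocyclic diene terminus, which also sets the link-bearing CH.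

**Ring C.** Dienone 26 is cut at the bond between the α-carbon of the ring-D ketone and the allylic CH2, giving bromide 25. Only one of the two enolates of 25 can reach the bromide, and it can do so only with the chain axial, which gives the cis ring fusion.

**Ring D and the side chain.** Bromide 25 comes from silyl ether 24. Ketone 24 is cut at the bond between the β-carbon of the enone 23 and C2 of the diene in boronate 22. Enone 23 is bought with the gem-dimethyl group and the ketone of ring D in place. Boronate 22 comes from the enynol 20 through silyl ether 21; the Z geometry of 20 places the CH2O arm where the ring closure needs it. The conjugate addition sets the one stereocentre of the right half that the others are relayed from.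

## Alternatives that were turned down

Alternative 1: The disconnection opens rings C and D of the right half to an acyclic epoxy-polyene. The bonds cut are the ring-fusion C–C bond, the CH2–CMe2 bond and the bond from the ring-fusion CH to the link-bearing CH. In the forward step an engineered class 2 terpene cyclase of the squalene–hopene family protonates the epoxide. The prenyl alkene attacks to give a cyclopentyl cation, a 1,2-alkyl shift expands it to the gem-dimethylcyclohexane, and the last alkene closes ring C before proton loss. The product is the cis-octalin diol A1.
- For it: one step makes two rings and four stereocentres, including the carbinol and the cis ring fusion. A1 is the right half at the oxidation level that the chosen route reaches only after ten steps. On step economy for the right half this alternative is clearly stronger.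
- Against it: an enzyme variant would have to be found that accepts this truncated substrate, follows the ring-expansion path, stops after two rings and loses the proton to one side only. Nothing in the step touches rings A and B, where five of the nine stereocentres and the seven-membered ether lie.
- Comparison: the chosen strategy pays for the right half with conventional steps, but it answers the harder structural question, the oxepane with its quaternary ring-fusion carbon.

Alternative 2: The disconnection is a one-carbon ring expansion of ring A. It cuts the two bonds to the carbon that will bear the hydroxyl. In the forward step dibromocarbene (CHBr3, KOt-Bu) adds to a six-membered cyclic enol ether fused to ring B, and Ag2CO3 in methanol opens the dibromocyclopropane to the bromo-oxepene methyl ketal A2.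
- For it: the chemistry is thermal and scalable, and the regiochemistry of both the carbene addition and the electrocyclic opening is fixed by the enol ether. The ring-fusion carbons come from a preformed bicyclic ketone, so no face has to be chosen at the quaternary carbon. On that point it is stronger than the photocycloaddition.
- Against it: A2 carries only one of the two methyl groups next to oxygen, and the second must be added to an oxocarbenium ion. The vinyl bromide must still become CH(OH) with control. Ring B in A2 has a masked ketone where the link must go and a CH2 where the tertiary carbinol must go, so both of those stereocentres remain to be built on the ring. The ketal forms as an epimer mixture and the opening uses silver in stoichiometric amount.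
- Comparison: the chosen strategy delivers O–CMe2–C=O complete and takes both ring-B stereocentres from one Sharpless epoxidation.

Alternative 3: The disconnection cuts the bond between CMe2 and the ring-fusion CH of ring D. In the forward step Fe(acac)3 and PhSiH3 transfer a hydrogen atom to a 1,1-disubstituted alkene. The tertiary radical adds 6-exo to the β-carbon of a cyclohexenone, and the α-keto radical is reduced and protonated, giving the cis-decalinone A3.
- For it: it forges the most hindered C–C bond of the right half under mild conditions and gives the cis ring fusion. For that bond it is more direct than anything in the chosen route, which avoids the problem by buying the gem-dimethyl ring.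
- Against it: the substrate needs the acyclic tertiary carbinol stereocentre in place beforehand. The link-bearing stereocentre of A3 is set by protonation and stays epimerisable next to the ketone. The ketone must then be turned into C(Me)=CH through a regiodefined enol triflate. Only the right half is addressed.
- Comparison: the chosen route sets the ring fusion and the link-bearing centre from ring geometry (intramolecular alkylation, hydroboration), and no epimerisable centre remains after the ketone is methylenated.

Key step: step 9

## Route

Remarks on the chemistry:
- The sense of induction in step 17 is taken from the known addition to cyclohex-2-enone; if it proves reversed, (R)-BINAP is used.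
- Compounds 7, 10 and 12 are carried as mixtures at a centre or double bond that disappears within two steps.

Step 1
Reactants: 1 geraniol
Product: 2 (2S,3S)-2,3-epoxygeraniol
Conditions: Ti(OiPr)4 (5 mol%), L-(+)-diethyl tartrate (6 mol%), t-BuOOH, 4 Å molecular sieves, CH2Cl2, −20 °C
Reagents that add atoms: tert-butyl hydroperoxide, CC(C)(C)OO
Why: Sharpless asymmetric epoxidation; the titanium tartrate binds the allylic alcohol, so only the 2,3-alkene reacts, and with the L-(+)-tartrate oxygen is delivered to the face that gives the (2S,3S)-epoxide, which fixes the future tertiary carbinol of ring B.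

Step 2
Reactants: 2 (2S,3S)-2,3-epoxygeraniol; 3 isopropenylmagnesium bromide
Product: 4 (2R,3S)-3,7-dimethyl-2-(prop-1-en-2-yl)oct-6-ene-1,3-diol
Conditions: 3 (3.5 equiv), CuI (10 mol%), THF, −30 → 0 °C; aq. NH4Cl
Reagents that add atoms: none
Why: Copper-catalysed Grignard opening of a 2,3-epoxy alcohol; the fully substituted C3 is closed to SN2 attack, so the isopropenyl group enters at C2 with inversion and sets the CH that will carry the link.

Step 3
Reactants: 4 (2R,3S)-3,7-dimethyl-2-(prop-1-en-2-yl)oct-6-ene-1,3-diol; 5 2,2-dimethoxypropane
Product: 6 (4S,5R)-2,2,4-trimethyl-4-(4-methylpent-3-en-1-yl)-5-(prop-1-en-2-yl)-1,3-dioxane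
Conditions: 5 (3 equiv), PPTS (5 mol%), CH2Cl2, rt
Reagents that add atoms: none
Why: Acid-catalysed transketalisation closes the six-membered dioxane on the 1,3-diol; it ties up the tertiary hydroxyl before an aldehyde is released four atoms away and later serves as the template of the tether.

Step 4
Reactants: 6 the dioxane diene
Product: 7 (4S,5R)-4-[2-(3,3-dimethyloxiran-2-yl)ethyl]-2,2,4-trimethyl-5-(prop-1-en-2-yl)-1,3-dioxane (both epimers at the oxirane CH)
Conditions: mCPBA (1.05 equiv), NaHCO3, CH2Cl2, −20 °C
Reagents that add atoms: 3-chloroperbenzoic acid, OOC(=O)c1cccc(Cl)c1
Why: Prilezhaev epoxidation is much faster at the trisubstituted alkene than at the 1,1-disubstituted isopropenyl group, which is also flanked by the dioxane, so one equivalent at low temperature should oxidise only the prenyl terminus; the new centre is destroyed in step 5.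

Step 5
Reactants: 7 the terminal epoxide
Product: 8 3-[(4S,5R)-2,2,4-trimethyl-5-(prop-1-en-2-yl)-1,3-dioxan-4-yl]propanal
Conditions: H5IO6 (1.2 equiv), THF–Et2O, 0 °C, short contact
Reagents that add atoms: none
Why: Periodic acid opens the trisubstituted epoxide at its tertiary carbon and cleaves the resulting glycol in one operation, releasing acetone and the aldehyde; brief exposure at 0 °C should spare the acetonide.

Step 6
Reactants: 8 the dioxanyl propanal; 9 2-methylbut-3-yn-2-ol
Product: 10 2-methyl-7-[(4S,5R)-2,2,4-trimethyl-5-(prop-1-en-2-yl)-1,3-dioxan-4-yl]hept-3-yne-2,5-diol (both epimers at C5)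
Conditions: 9 (1.5 equiv), n-BuLi (3.0 equiv), THF, −78 → 0 °C; then 8, −78 °C; aq. NH4Cl
Reagents that add atoms: none
Why: Addition of a lithium acetylide to an aldehyde; the dianion of 9 needs no protecting group, and both carbinol epimers are used because the centre is oxidised in step 7.

Step 7
Reactants: 10 the propargylic diol
Product: 11 2-hydroxy-2-methyl-7-[(4S,5R)-2,2,4-trimethyl-5-(prop-1-en-2-yl)-1,3-dioxan-4-yl]hept-3-yn-5-one
Conditions: Dess–Martin periodinane, NaHCO3, CH2Cl2, 0 °C → rt
Reagents that add atoms: none
Why: Dess–Martin oxidation of the secondary propargylic alcohol gives the ynone; the tertiary alcohol cannot be oxidised and the buffered medium leaves the acetonide alone.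

Step 8
Reactants: 11 the hydroxy ynone
Product: 13 2,2-dimethyl-5-{2-[(4S,5R)-2,2,4-trimethyl-5-(prop-1-en-2-yl)-1,3-dioxan-4-yl]ethyl}furan-3(2H)-one, via enaminone 12 (not isolated)
Conditions: Et2NH, EtOH, rt; then 10% aq. AcOH, THF, rt
Reagents that add atoms: water, O
Why: Conjugate addition of the amine at the alkyne carbon next to CMe2OH gives enaminone 12; aqueous acid hydrolyses it to the 1,3-diketone, whose tertiary hydroxyl closes onto the distal carbonyl and loses water (cyclodehydration), the standard entry to 2,2-dimethylfuran-3(2H)-ones.

Step 9
Reactants: 13 the furanone with the dioxane-tethered isopropenyl group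
Product: 14 tetracyclic cyclobutane photoadduct (tetrahydrofuranone, cyclobutane, ring B and dioxane; cis cyclobutane fusions; ring B trans-fused to the dioxane)
Conditions: hν (medium-pressure Hg lamp, Pyrex filter, λ > 300 nm), degassed MeCN (5 mM), 0 °C
Reagents that add atoms: none
Why: Excitation of the furanone and intersystem crossing give the enone triplet, whose β-carbon C5 bonds to the internal carbon of the isopropenyl group through a chair-like six-membered transition state (closing ring B), and the triplet 1,4-diradical then closes the cyclobutane between the furanone α-carbon and the CH2 terminus after spin inversion. The closest known reaction type is the intramolecular enone–alkene (2+2) photocycloaddition of 3(2H)-furanones and other vinylogous esters carrying a four-atom tether, which gives straight adducts. Ring B closes in the 6-exo sense with respect to the alkene; the four-membered ring closes by radical recombination and is cis-fused to both the five- and the six-membered ring for reasons of strain. The quaternary ring-fusion carbon is set in the first bond formation: the trans-fused dioxane holds the carbinol methyl axial and the CH2O arm equatorial on the incipient ring B, and the isopropenyl group should react from its preferred rotamer, in which the ring C–H eclipses C=CH2, so that its methyl becomes axial and the CH2 terminus equatorial, as the target requires. The configurations at the O-bearing carbon and at the α-carbon follow from the cis fusions and are both erased in step 10. The step needs straight and not crossed regiochemistry, which the tether length secures, since no five-membered ring can form and the six-membered ring is the smallest available. It also needs the face selection just described, which rests on allylic strain working against a developing 1,3-diaxial methyl–methyl contact and is the uncertain point of the route. Irradiation through Pyrex keeps the saturated ketone of the product outside the absorbing window.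

Step 10
Reactants: 14 the photoadduct
Product: 15 trans-fused oxepan-3-one (rings A and B, acetonide intact)
Conditions: SmI2 (2.5 equiv), HMPA, t-BuOH, THF, −78 → −40 °C
Reagents that add atoms: none
Why: Electron transfer gives the ketyl, which fragments the strained cyclobutane bond to the O-bearing carbon to give a samarium enolate and a tertiary α-alkoxy radical (reductive cyclobutane fragmentation, the radical counterpart of a de Mayo ring expansion). A second electron and a proton then put hydrogen on the ring-fusion carbon from the axial direction, anti to the axial methyl on the neighbouring quaternary carbon, which gives the trans ring fusion.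

Step 11
Reactants: 15 the oxepan-3-one
Product: 16 secondary alcohol with the (S)-configured carbinol of ring A (acetonide intact)
Conditions: (R)-2-methyl-CBS-oxazaborolidine (0.5 equiv), BH3·SMe2, THF, −20 °C; MeOH
Reagents that add atoms: none
Why: Corey–Bakshi–Shibata reduction under reagent control; the O-bearing CMe2 flank is the large group and the CH2 flank the small one, so the (R)-catalyst should deliver hydride to give the (S)-carbinol, with the hydroxyl trans to the angular methyl.

Step 12
Reactants: 16 the acetonide alcohol
Product: 17 triol (primary, secondary and tertiary hydroxyl)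
Conditions: AcOH–H2O–THF (3:1:1), 40 °C
Reagents that add atoms: none
Why: Mild aqueous acid hydrolyses the strained acetonide of the tertiary 1,3-diol; the cyclic ether and the equatorial tertiary alcohol should not ionise under these conditions.

Step 13
Reactants: 17 the triol
Product: 18 tris(triethylsilyl) ether
Conditions: Et3SiOTf (4 equiv), 2,6-lutidine, CH2Cl2, −78 → 0 °C
Reagents that add atoms: triethylsilyl trifluoromethanesulfonate, CC[Si](CC)(CC)OS(=O)(=O)C(F)(F)F
Why: The silyl triflate is reactive enough to silylate the tertiary hydroxyl as well, so one operation protects all three alcohols and blocks retro-aldol cleavage at the later β-oxy aldehyde.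

Step 14
Reactants: 18 the tris(triethylsilyl) ether
Product: 19 left-half aldehyde (secondary and tertiary triethylsilyl ethers kept)
Conditions: (COCl)2, DMSO, CH2Cl2, −78 → −40 °C; then Et3N, −78 → 0 °C
Reagents that add atoms: none
Why: Under Swern conditions a primary triethylsilyl ether is cleaved by the activated sulfoxide and oxidised in the same flask, while the secondary and tertiary silyl ethers survive; the aldehyde is equatorial and its α-hydrogen is shielded, so epimerisation is not expected.

Step 15
Reactants: 20 (Z)-3-methylpent-2-en-4-yn-1-ol
Product: 21 tert-butyldimethylsilyl ether of 20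
Conditions: t-BuMe2SiCl, imidazole, CH2Cl2, 0 °C → rt
Reagents that add atoms: tert-butyldimethylsilyl chloride, CC(C)(C)[Si](C)(C)Cl
Why: Standard silylation of a primary allylic alcohol; it keeps the hydroxyl from binding to boron in the next two steps.

Step 16
Reactants: 21 the silylated enyne
Product: 22 2-[(3Z)-5-(tert-butyldimethylsilyloxy)-3-methylpenta-1,3-dien-2-yl]-4,4,5,5-tetramethyl-1,3,2-dioxaborolane
Conditions: B2pin2, CuCl (5 mol%), 1,3-bis(2,4,6-trimethylphenyl)imidazolinium chloride (5 mol%), NaOt-Bu (10 mol%), MeOH (2 equiv), THF, −20 °C → rt
Reagents that add atoms: bis(pinacolato)diboron, CC1(C)OB(OC1(C)C)B1OC(C)(C)C(C)(C)O1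
Why: Copper-catalysed protoboration of a terminal alkyne (syn addition of copper–boryl, then protonation by methanol); with a conjugating substituent on the alkyne and a small N-aryl carbene ligand, boron should go to the internal carbon, giving the 2-boryl diene with the Z alkene untouched.

Step 17
Reactants: 22 the dienylboronate; 23 4,4-dimethylcyclohex-2-en-1-one
Product: 24 (R)-3-[(3Z)-5-(tert-butyldimethylsilyloxy)-3-methylpenta-1,3-dien-2-yl]-4,4-dimethylcyclohexan-1-one
Conditions: 22 (1.5 equiv), [Rh(cod)Cl]2 (2.5 mol%), (S)-BINAP (6 mol%), aq. KOH, 1,4-dioxane, 60 °C
Reagents that add atoms: none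
Why: Hayashi–Miyaura asymmetric conjugate addition; boron-to-rhodium transmetalation gives an alkenylrhodium species that adds to the enone β-carbon on the face selected by the bisphosphine, and water releases the ketone. This sets the ring-fusion CH next to the gem-dimethyl carbon; additions of α-branched alkenylboron reagents to 4,4-disubstituted cyclic enones are known.

Step 18
Reactants: 24 the silyloxy dienyl ketone
Product: 25 (R)-3-[(3Z)-5-bromo-3-methylpenta-1,3-dien-2-yl]-4,4-dimethylcyclohexan-1-one
Conditions: PPh3, Br2 (preformed Ph3PBr2), CH2Cl2, 0 °C → rt
Reagents that add atoms: triphenylphosphine dibromide, Br[P+](c1ccccc1)(c1ccccc1)c1ccccc1.[Br-]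
Why: The bromophosphonium salt converts a primary silyl ether directly into the bromide (activation at oxygen, then displacement by bromide); the ketone and the diene are inert to it.

Step 19
Reactants: 25 the allylic bromide
Product: 26 cis-4,4,6-trimethyl-5-methylidene-3,4,4a,5,8,8a-hexahydronaphthalen-1(2H)-one (ring-fusion hydrogens on one face)
Conditions: KOt-Bu (1.1 equiv), t-BuOH–THF, −20 → 0 °C; pH 7 buffer
Reagents that add atoms: none
Why: Intramolecular enolate alkylation; the two enolates interconvert and only the one at the carbon next to the side chain can reach the allylic bromide (6-exo-tet, closing ring C). The chain must sit axial to attack the enolate face, which gives the cis-fused ketone as the kinetic product; low temperature and a neutral quench guard the ring fusion against epimerisation.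

Step 20
Reactants: 26 the cis-fused dienone
Product: 28 cis-5-(hydroxymethyl)-4,4,6-trimethyl-3,4,4a,5,8,8a-hexahydronaphthalen-1(2H)-one (5-H on the face of the ring-fusion hydrogens), via alkylborane 27 (not isolated)
Conditions: Sia2BH (from BH3·THF and 2-methylbut-2-ene), THF, 0 °C; then H2O2, pH 7 phosphate buffer, 0 °C → rt
Reagents that add atoms: hydrogen peroxide, OO
Why: Hydroboration–oxidation; the hindered borane adds to the terminal CH2 of the diene far faster than it reduces the α-branched ketone, and it approaches from the convex face, away from ring D, so the new hydrogen on the link-bearing carbon is cis to the ring-fusion hydrogens. The buffered oxidation retains that configuration and avoids base at the ring fusion.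

Step 21
Reactants: 28 the hydroxy ketone
Product: 29 1-phenyl-1H-tetrazol-5-yl sulfide of 28
Conditions: 1-phenyl-1H-tetrazole-5-thiol, PPh3, DIAD, THF, 0 °C → rt
Reagents that add atoms: 1-phenyl-1H-tetrazole-5-thiol, Sc1nnnn1-c1ccccc1
Why: Mitsunobu thioetherification of a primary alcohol with the acidic heteroaryl thiol; the conditions are close to neutral and leave the ketone and its α-centre alone.

Step 22
Reactants: 29 the keto sulfide
Product: 30 sulfide with an exocyclic methylene in place of the ketone
Conditions: Zn, CH2Br2, TiCl4 (preformed reagent), THF–CH2Cl2, 0 °C → rt
Reagents that add atoms: dibromomethane, BrCBr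
Why: Takai–Lombardo methylenation; the non-basic zinc–titanium methylene reagent converts hindered, enolisable ketones without epimerisation, and from here on the ring fusion is fixed.

Step 23
Reactants: 30 the sulfide
Product: 31 1-phenyl-1H-tetrazol-5-yl sulfone
Conditions: (NH4)6Mo7O24·4H2O (10 mol%), 30% H2O2, EtOH, 0 °C → rt
Reagents that add atoms: hydrogen peroxide, OO
Why: Molybdate-catalysed peroxide oxidation takes the sulfide to the sulfone and is selective for sulfur over unactivated di- and trisubstituted alkenes.

Step 24
Reactants: 31 the sulfone with the exocyclic methylene
Product: 33 right-half sulfone with the tertiary carbinol of ring D, via organomercurial 32 (not isolated)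
Conditions: Hg(OAc)2, THF–H2O, rt; then NaBH4, aq. NaOH, 0 °C
Reagents that add atoms: water, O
Why: Oxymercuration–demercuration; the 1,1-disubstituted alkene reacts far faster than the trisubstituted ring alkene, and water attacks the tertiary carbon of the mercurinium ion from the convex face. The hydroxyl therefore ends on the side of the ring-fusion hydrogens and the new methyl on the concave side, the opposite of what methyl addition to the ketone would give.

Step 25
Reactants: 19 the left-half aldehyde; 33 the right-half sulfone
Product: 34 coupled (E)-alkene, bis(triethylsilyl) ether
Conditions: 33 (1.2 equiv), KN(SiMe3)2 (2.5 equiv), DME, −78 °C; then 19, −78 °C → rt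
Reagents that add atoms: none
Why: Julia–Kocienski olefination; the first equivalent of base parks the tertiary hydroxyl as its alkoxide and the second forms the sulfonyl carbanion, which adds to the aldehyde and, after Smiles rearrangement, loses SO2 and the tetrazolone. The alkene geometry does not matter because the double bond is reduced in step 26.

Step 26
Reactants: 34 the coupled alkene
Product: 35 saturated bis(triethylsilyl) ether of the target
Conditions: 2-nitrobenzenesulfonylhydrazide (excess, in portions), Et3N, CH2Cl2, rt
Reagents that add atoms: none
Why: Diimide transfers two hydrogens in a concerted syn fashion and reduces a 1,2-disubstituted alkene much faster than a trisubstituted one; no metal hydride is present, so the ring alkene stays where it is.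

Step 27
Reactants: 35 the bis(triethylsilyl) ether
Product: 36 target
Conditions: Bu4NF, THF, rt → 45 °C
Reagents that add atoms: none
Why: Fluoride cleaves the secondary and the tertiary triethylsilyl ether under non-acidic conditions, which the two tertiary alcohols and the trisubstituted alkene tolerate.

## Compound list

1 | geraniol | CC(C)=CCC/C(C)=C/CO | starting material
2 | (2S,3S)-2,3-epoxygeraniol | OC[C@@H]1O[C@@]1(C)CCC=C(C)C | intermediate
3 | isopropenylmagnesium bromide | CC(=C)[Mg]Br | starting material
4 | (2R,3S)-3,7-dimethyl-2-(prop-1-en-2-yl)oct-6-ene-1,3-diol | OC[C@H]([C@@](C)(O)CCC=C(C)C)C(C)=C | intermediate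
5 | 2,2-dimethoxypropane | COC(C)(C)OC | starting material
6 | (4S,5R)-2,2,4-trimethyl-4-(4-methylpent-3-en-1-yl)-5-(prop-1-en-2-yl)-1,3-dioxane | CC(C)=CCC[C@]1(C)OC(C)(C)OC[C@H]1C(C)=C | intermediate
7 | (4S,5R)-4-[2-(3,3-dimethyloxiran-2-yl)ethyl]-2,2,4-trimethyl-5-(prop-1-en-2-yl)-1,3-dioxane, both oxirane epimers | CC1(C)OC1CC[C@]1(C)OC(C)(C)OC[C@H]1C(C)=C | intermediate
8 | 3-[(4S,5R)-2,2,4-trimethyl-5-(prop-1-en-2-yl)-1,3-dioxan-4-yl]propanal | O=CCC[C@]1(C)OC(C)(C)OC[C@H]1C(C)=C | intermediate
9 | 2-methylbut-3-yn-2-ol | CC(C)(O)C#C | starting material
10 | 2-methyl-7-[(4S,5R)-2,2,4-trimethyl-5-(prop-1-en-2-yl)-1,3-dioxan-4-yl]hept-3-yne-2,5-diol, both C5 epimers | CC(C)(O)C#CC(O)CC[C@]1(C)OC(C)(C)OC[C@H]1C(C)=C | intermediate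
11 | 2-hydroxy-2-methyl-7-[(4S,5R)-2,2,4-trimethyl-5-(prop-1-en-2-yl)-1,3-dioxan-4-yl]hept-3-yn-5-one | CC(C)(O)C#CC(=O)CC[C@]1(C)OC(C)(C)OC[C@H]1C(C)=C | intermediate
12 | 4-(diethylamino)-2-hydroxy-2-methyl-7-[(4S,5R)-2,2,4-trimethyl-5-(prop-1-en-2-yl)-1,3-dioxan-4-yl]hept-3-en-5-one, alkene geometry not defined | CCN(CC)C(=CC(=O)CC[C@]1(C)OC(C)(C)OC[C@H]1C(C)=C)C(C)(C)O | intermediate
13 | 2,2-dimethyl-5-{2-[(4S,5R)-2,2,4-trimethyl-5-(prop-1-en-2-yl)-1,3-dioxan-4-yl]ethyl}furan-3(2H)-one | CC1(C)OC(CC[C@]2(C)OC(C)(C)OC[C@H]2C(C)=C)=CC1=O | intermediate
14 | tetracyclic cyclobutane photoadduct | CC1(C)O[C@@]23CC[C@]4(C)OC(C)(C)OC[C@H]4[C@]2(C)C[C@H]3C1=O | intermediate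
15 | trans-fused oxepan-3-one, acetonide | CC1(C)OC[C@H]2[C@]3(C)CCC(=O)C(C)(C)O[C@H]3CC[C@]2(C)O1 | intermediate
16 | trans-fused oxepan-3-ol with (S)-carbinol, acetonide | CC1(C)OC[C@H]2[C@]3(C)CC[C@H](O)C(C)(C)O[C@H]3CC[C@]2(C)O1 | intermediate
17 | left-half triol | OC[C@H]1[C@]2(C)CC[C@H](O)C(C)(C)O[C@H]2CC[C@]1(C)O | intermediate
18 | left-half tris(triethylsilyl) ether | CC[Si](CC)(CC)OC[C@H]1[C@]2(C)CC[C@H](O[Si](CC)(CC)CC)C(C)(C)O[C@H]2CC[C@]1(C)O[Si](CC)(CC)CC | intermediate
19 | left-half aldehyde, bis(triethylsilyl) ether | O=C[C@H]1[C@]2(C)CC[C@H](O[Si](CC)(CC)CC)C(C)(C)O[C@H]2CC[C@]1(C)O[Si](CC)(CC)CC | intermediate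
20 | (Z)-3-methylpent-2-en-4-yn-1-ol | C#C/C(C)=C\CO | starting material
21 | tert-butyldimethylsilyl ether of (Z)-3-methylpent-2-en-4-yn-1-ol | C#C/C(C)=C\CO[Si](C)(C)C(C)(C)C | intermediate
22 | 2-[(3Z)-5-(tert-butyldimethylsilyloxy)-3-methylpenta-1,3-dien-2-yl]-4,4,5,5-tetramethyl-1,3,2-dioxaborolane | C=C(B1OC(C)(C)C(C)(C)O1)/C(C)=C\CO[Si](C)(C)C(C)(C)C | intermediate
23 | 4,4-dimethylcyclohex-2-en-1-one | CC1(C)CCC(=O)C=C1 | starting material
24 | (R)-3-[(3Z)-5-(tert-butyldimethylsilyloxy)-3-methylpenta-1,3-dien-2-yl]-4,4-dimethylcyclohexan-1-one | O=C1C[C@@H](C(=C)/C(C)=C\CO[Si](C)(C)C(C)(C)C)C(C)(C)CC1 | intermediate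
25 | (R)-3-[(3Z)-5-bromo-3-methylpenta-1,3-dien-2-yl]-4,4-dimethylcyclohexan-1-one | O=C1C[C@@H](C(=C)/C(C)=C\CBr)C(C)(C)CC1 | intermediate
26 | cis-4,4,6-trimethyl-5-methylidene-3,4,4a,5,8,8a-hexahydronaphthalen-1(2H)-one | CC1=CC[C@H]2[C@@H](C1=C)C(C)(C)CCC2=O | intermediate
27 | bis(3-methylbutan-2-yl)borane adduct at the exocyclic CH2 of 26 | CC1=CC[C@H]2[C@@H]([C@@H]1CB(C(C)C(C)C)C(C)C(C)C)C(C)(C)CCC2=O | intermediate
28 | cis-5-(hydroxymethyl)-4,4,6-trimethyl-3,4,4a,5,8,8a-hexahydronaphthalen-1(2H)-one, 5-H cis to 4a-H and 8a-H | CC1=CC[C@H]2[C@@H]([C@@H]1CO)C(C)(C)CCC2=O | intermediate
29 | 1-phenyl-1H-tetrazol-5-yl sulfide of 28 | CC1=CC[C@H]2[C@@H]([C@@H]1CSc1nnnn1-c1ccccc1)C(C)(C)CCC2=O | intermediate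
30 | tetrazolyl sulfide with exocyclic methylene on ring D | CC1=CC[C@H]2[C@@H]([C@@H]1CSc1nnnn1-c1ccccc1)C(C)(C)CCC2=C | intermediate
31 | tetrazolyl sulfone with exocyclic methylene on ring D | CC1=CC[C@H]2[C@@H]([C@@H]1CS(=O)(=O)c1nnnn1-c1ccccc1)C(C)(C)CCC2=C | intermediate
32 | acetoxymercuriomethyl carbinol from 31 | CC1=CC[C@H]2[C@@H]([C@@H]1CS(=O)(=O)c1nnnn1-c1ccccc1)C(C)(C)CC[C@]2(C[Hg]OC(C)=O)O | intermediate
33 | right-half tetrazolyl sulfone with the tertiary carbinol of ring D | CC1=CC[C@H]2[C@@H]([C@@H]1CS(=O)(=O)c1nnnn1-c1ccccc1)C(C)(C)CC[C@]2(C)O | intermediate
34 | coupled (E)-alkene, bis(triethylsilyl) ether | CC1=CC[C@H]2[C@@H]([C@@H]1/C=C/[C@H]1[C@]3(C)CC[C@H](O[Si](CC)(CC)CC)C(C)(C)O[C@H]3CC[C@]1(C)O[Si](CC)(CC)CC)C(C)(C)CC[C@]2(C)O | intermediate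
35 | bis(triethylsilyl) ether of the target | CC1=CC[C@H]2[C@@H]([C@@H]1CC[C@H]1[C@]3(C)CC[C@H](O[Si](CC)(CC)CC)C(C)(C)O[C@H]3CC[C@]1(C)O[Si](CC)(CC)CC)C(C)(C)CC[C@]2(C)O | intermediate
36 | target | CC1=CC[C@H]2[C@@H]([C@@H]1CC[C@H]1[C@]3(C)CC[C@H](O)C(C)(C)O[C@H]3CC[C@]1(C)O)C(C)(C)CC[C@]2(C)O | target

## Step count and least certain steps

Total: 27 steps. Longest linear sequence: 17 steps (steps 1–14 and 25–27). The right half is made in a ten-step branch (steps 15–24) that joins at step 25.

**Step 9 (key step).** The likely failure is poor face selection at the isopropenyl group. Attack on the other face puts the alkene CH2 axial and the methyl equatorial, and that epimer cannot lead to a trans-fused oxepane. A contributing weakness is that a 2,2-dimethyl-1,3-dioxane with a quaternary C4 cannot sit in a clean chair, so the template is softer than drawn.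

The fallback changes the template. It sets out from 13 and returns at 17:
- Aqueous acetic acid removes the acetonide to give the furanone diol F1.
- 1,1'-Carbonyldiimidazole closes the cyclic carbonate F2. Its flat carbonate carbon carries no axial substituent, so the trans-fused template is rigid.
- Irradiation as in step 9 gives the carbonate photoadduct F3.
- SmI2 fragmentation gives the oxepanone carbonate F4.
- Reduction as in step 11 gives the hydroxy carbonate F5.
- K2CO3 in methanol cleaves the carbonate to 17.

**Step 10.** The likely failure is cleavage of the wrong cyclobutane bond. The bond outside the five-membered ring overlaps better with the ketyl, and its cleavage would leave a methyl-substituted tetrahydrofuranone. The α-alkoxy radical may also be reduced too slowly, with loss of control at the ring-fusion hydrogen.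

The fallback uses ionic instead of radical chemistry. It sets out from 14 and returns at 15. Catalytic Et3SiOTf with Et3SiH and a hindered pyridine in CH2Cl2 at −78 °C opens the alkoxy-substituted cyclobutane in the push–pull sense, since only the bond to the O-bearing carbon can give an oxocarbenium ion. Axial hydride capture gives the triethylsilyl enol ether F6, and mild hydrolysis gives 15.

**Step 17.** The likely failures are slow addition to the β-carbon next to the quaternary centre, with protodeboronation of 22 taking over, and insufficient enantioselectivity.

The fallback uses a more electrophilic, symmetric acceptor. It sets out from 23 and returns at 24. DDQ dehydrogenates 23 to 4,4-dimethylcyclohexa-2,5-dien-1-one F8. The same rhodium-catalysed addition of 22 then differentiates the two enantiotopic faces of either alkene and gives the enone adduct F9. Conjugate reduction of the remaining enone with [(Ph3P)CuH]6 gives 24.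

**Step 16.** The likely failure is delivery of boron to the terminal alkyne carbon, which would give the linear dienylboronate.

The fallback sets out from 21 and returns at 22. Haloboration with B-bromo-9-borabicyclo[3.3.1]nonane followed by protonolysis with acetic acid gives the 2-bromodiene F7 with Markovnikov regiochemistry. Miyaura borylation (PdCl2(dppf), B2pin2, KOPh) gives 22.

**Step 19.** The likely failure is epimerisation of the kinetic cis ring fusion by the alkoxide once the ring has closed. O-alkylation is a lesser risk.

The fallback avoids base in the ring-closing event. It sets out from 25 and returns at 26. Me3SiOTf and i-Pr2NEt give the trimethylsilyl enol ether F10 together with its regioisomer. ZnBr2 in CH2Cl2 then ionises the allylic bromide, and only F10 can capture it intramolecularly to give 26. The regioisomer is hydrolysed back to 25 and recycled.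

**Step 25.** The likely failure is that the sulfonyl carbanion does not add to the very hindered aldehyde and instead condenses with itself, or that the β-silyloxy aldehyde eliminates.

The fallback joins the halves by alkylation. It sets out from 19 and returns at 35:
- NaBH4 gives the primary alcohol F11.
- I2, PPh3 and imidazole give the iodide F12.
- The dianion of 33 (LiN(SiMe3)2, HMPA) is alkylated with F12 to give the alkylated sulfone F13.
- Reductive desulfonylation with SmI2 and HMPA gives 35, and step 26 is then not needed.

## Further compounds

F1 | step 9 | furanone diol | CC1(C)OC(CC[C@](C)(O)[C@@H](CO)C(C)=C)=CC1=O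
F2 | step 9 | cyclic carbonate of the furanone diol | CC1(C)OC(CC[C@]2(C)OC(=O)OC[C@H]2C(C)=C)=CC1=O
F3 | step 9 | carbonate photoadduct | CC1(C)O[C@@]23CC[C@]4(C)OC(=O)OC[C@H]4[C@]2(C)C[C@H]3C1=O
F4 | step 9 | oxepanone carbonate | O=C1OC[C@H]2[C@]3(C)CCC(=O)C(C)(C)O[C@H]3CC[C@]2(C)O1
F5 | step 9 | hydroxy carbonate | O=C1OC[C@H]2[C@]3(C)CC[C@H](O)C(C)(C)O[C@H]3CC[C@]2(C)O1
F6 | step 10 | triethylsilyl enol ether of 15 | CC1(C)OC[C@H]2[C@]3(C)CC=C(O[Si](CC)(CC)CC)C(C)(C)O[C@H]3CC[C@]2(C)O1
F7 | step 16 | 2-bromodiene | C=C(Br)/C(C)=C\CO[Si](C)(C)C(C)(C)C
F8 | step 17 | 4,4-dimethylcyclohexa-2,5-dien-1-one | CC1(C)C=CC(=O)C=C1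
F9 | step 17 | enone adduct | O=C1C[C@@H](C(=C)/C(C)=C\CO[Si](C)(C)C(C)(C)C)C(C)(C)C=C1
F10 | step 19 | trimethylsilyl enol ether | C[Si](C)(C)OC1=C[C@@H](C(=C)/C(C)=C\CBr)C(C)(C)CC1
F11 | step 25 | primary alcohol | OC[C@H]1[C@]2(C)CC[C@H](O[Si](CC)(CC)CC)C(C)(C)O[C@H]2CC[C@]1(C)O[Si](CC)(CC)CC
F12 | step 25 | iodide | IC[C@H]1[C@]2(C)CC[C@H](O[Si](CC)(CC)CC)C(C)(C)O[C@H]2CC[C@]1(C)O[Si](CC)(CC)CC
F13 | step 25 | alkylated sulfone, both epimers at the sulfonyl carbon | CC1=CC[C@H]2[C@@H]([C@@H]1C(C[C@H]1[C@]3(C)CC[C@H](O[Si](CC)(CC)CC)C(C)(C)O[C@H]3CC[C@]1(C)O[Si](CC)(CC)CC)S(=O)(=O)c1nnnn1-c1ccccc1)C(C)(C)CC[C@]2(C)O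
A1 | alternative 1 | cis-octalin diol | CC1=CC[C@H]2[C@@H]([C@@H]1CO)C(C)(C)CC[C@]2(C)O
A2 | alternative 2 | bromo-oxepene methyl ketal | COC1(C)O[C@H]2CCCC3(OCCO3)[C@]2(C)CC=C1Br
A3 | alternative 3 | cis-decalinone with the silyloxymethyl arm | O=C1CC[C@H]2[C@@H]([C@@H]1CO[Si](C)(C)C(C)(C)C)C(C)(C)CC[C@]2(C)O
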